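**Retrosynthetic overview**
1. The target is the 8–5′ dehydrodimer of isoliquiritigenin; its only non-aromatic ring, the dihydrofuran, is closed last.
2. Key disconnection: the O1–C2 bond of the dihydrofuran, leading back to an achiral seco-dimer (an α-aryl chalcone with a free ortho-phenol). In the forward direction a catalytic enantioselective C–O ring closure sets C2, and C3 follows by equilibration to trans.
3. Second disconnection: the aryl–Cα bond of the seco-dimer, leading back to two molecules of isoliquiritigenin (oxidative phenol coupling; the racemic cyclic dimer is opened by base in the same flask).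
4. Third disconnection: the chalcone C=C, leading back to 2,4-dihydroxyacetophenone and 4-hydroxybenzaldehyde (Claisen–Schmidt).
5. Ring order: all benzene rings are bought; the dihydrofuran ring forms transiently as a racemate in step 2, is reopened, and is closed for good, enantioselectively, in step 3.

Assumption: the target is the (2S,3S)-trans isomer as drawn (C2 aryl and C3 aroyl on opposite faces, the enone double bond E); the catalyst enantiomer in step 3 is the one that gives the (2S) product.

**Step 1**
Reactants: 1 1-(2,4-dihydroxyphenyl)ethanone; 2 4-hydroxybenzaldehyde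
Product: 3 isoliquiritigenin [(2E)-1-(2,4-dihydroxyphenyl)-3-(4-hydroxyphenyl)prop-2-en-1-one]
Conditions: KOH (60% aq, 12 equiv), EtOH, rt, 48 h; then HCl (2 M) to pH 3
Reagents that add atoms: none
Why: Claisen–Schmidt (crossed aldol) condensation, in which the methyl ketone enolate adds to the non-enolisable aldehyde and E1cB dehydration gives the conjugated chalcone as its thermodynamically favoured E isomer; no stereocentre is formed and the phenols are only deprotonated, so no protection is needed.

**Step 2**
Reactants: 3 isoliquiritigenin (two molecules)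
Product: 5 seco-dimer (2E)-1-(2,4-dihydroxyphenyl)-2-{5-[(1E)-3-(2,4-dihydroxyphenyl)-3-oxoprop-1-en-1-yl]-2-hydroxyphenyl}-3-(4-hydroxyphenyl)prop-2-en-1-one, via racemic trans-dihydrobenzofuran dimer 4 (not isolated)
Conditions: Ag2O (0.55 equiv), acetone/toluene 1:2, rt, dark, 16 h; filter (Celite); then NaOH (2 M aq, degassed), THF, rt, Ar, 4 h; then HCl (1 M, 0 °C) to pH 3
Reagents that add atoms: none
Why: Biomimetic phenol oxidative coupling followed by E1cB ring opening: Ag2O removes one electron from the styrene-conjugated 4-hydroxyl of ring B, the radicals couple C8–C5′ (α-carbon of one enone to the position ortho to the phenol of the other) as with p-coumarate and ferulate esters, the para-quinone methide is trapped 5-exo by the neighbouring phenol to give racemic trans-4, and hydroxide then removes the acidic α-keto benzylic C3–H and expels the aryloxide, so that both stereocentres are erased on purpose and the achiral, base-stable α-aryl chalcone 5 results (either alkene isomer of 5 is usable in step 3).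

**Step 3**
Reactants: 5 seco-dimer
Product: 8 target (2E)-3-[(2S,3S)-3-(2,4-dihydroxybenzoyl)-2-(4-hydroxyphenyl)-2,3-dihydro-1-benzofuran-5-yl]-1-(2,4-dihydroxyphenyl)prop-2-en-1-one, via quinone methide enol tautomer 6 (not isolated), via cis-(2S,3R) epimer 7 (not isolated)
Conditions: TRIP N-triflylphosphoramide [3,3′-bis(2,4,6-triisopropylphenyl)-1,1′-binaphthalene-2,2′-diyl N-triflylphosphoramide] (10 mol%, with the enantiomer chosen for (2S,3S)-8), toluene/EtOAc 3:1 (0.02 M), 0 °C → rt, 24–48 h
Reagents that add atoms: none
Why: Proposed new method: a chiral Brønsted acid-catalysed asymmetric cycloisomerisation (a net 5-endo hydroalkoxylation made kinetically accessible as a 5-exo process), in which the acid moves the proton of the 4-hydroxyphenyl group to the aroyl oxygen to give the vinylogous para-quinone methide enol 6, the chiral phosphoramidate then bridges the enol O–H and the attacking ortho-phenol O–H that flank the electrophilic benzylic carbon so that the O1–C2 bond forms on one face only and fixes C2 as S, and the α-keto benzylic C3 (first protonated partly to cis-7) equilibrates through its enol under the same acid to the more stable trans (2S,3S) arrangement without touching C2; the closest known reaction types are chiral phosphoric acid-catalysed enantioselective 1,6-additions to para-quinone methides generated in situ and organocatalytic asymmetric intramolecular oxa-Michael cyclisations of hydroxychalcones to flavanones.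

**Compound list**
1 | 1-(2,4-dihydroxyphenyl)ethanone (2′,4′-dihydroxyacetophenone) | CC(=O)c1ccc(O)cc1O | starting material
2 | 4-hydroxybenzaldehyde | O=Cc1ccc(O)cc1 | starting material
3 | isoliquiritigenin, (2E)-1-(2,4-dihydroxyphenyl)-3-(4-hydroxyphenyl)prop-2-en-1-one | O=C(/C=C/c1ccc(O)cc1)c1ccc(O)cc1O | intermediate
4 | racemic trans dimer, rac-(2E)-3-[(2S*,3S*)-3-(2,4-dihydroxybenzoyl)-2-(4-hydroxyphenyl)-2,3-dihydro-1-benzofuran-5-yl]-1-(2,4-dihydroxyphenyl)prop-2-en-1-one (1:1 mixture of enantiomers, one drawn) | O=C(/C=C/c1ccc2c(c1)[C@H](C(=O)c1ccc(O)cc1O)[C@@H](c1ccc(O)cc1)O2)c1ccc(O)cc1O | intermediate (not isolated)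
5 | seco-dimer, (2E)-1-(2,4-dihydroxyphenyl)-2-{5-[(1E)-3-(2,4-dihydroxyphenyl)-3-oxoprop-1-en-1-yl]-2-hydroxyphenyl}-3-(4-hydroxyphenyl)prop-2-en-1-one (achiral) | O=C(c1ccc(O)cc1O)/C(c1cc(/C=C/C(=O)c2ccc(O)cc2O)ccc1O)=C/c1ccc(O)cc1 | intermediate
6 | quinone methide enol tautomer of 5, 4-[3-(2,4-dihydroxyphenyl)-2-{5-[(1E)-3-(2,4-dihydroxyphenyl)-3-oxoprop-1-en-1-yl]-2-hydroxyphenyl}-3-hydroxyprop-2-en-1-ylidene]cyclohexa-2,5-dien-1-one (enol and methide geometry not defined) | O=C1C=CC(=CC(c2cc(/C=C/C(=O)c3ccc(O)cc3O)ccc2O)=C(O)c2ccc(O)cc2O)C=C1 | intermediate (not isolated)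
7 | cis epimer, (2E)-3-[(2S,3R)-3-(2,4-dihydroxybenzoyl)-2-(4-hydroxyphenyl)-2,3-dihydro-1-benzofuran-5-yl]-1-(2,4-dihydroxyphenyl)prop-2-en-1-one | O=C(/C=C/c1ccc2c(c1)[C@@H](C(=O)c1ccc(O)cc1O)[C@@H](c1ccc(O)cc1)O2)c1ccc(O)cc1O | intermediate (not isolated)
8 | (2E)-3-[(2S,3S)-3-(2,4-dihydroxybenzoyl)-2-(4-hydroxyphenyl)-2,3-dihydro-1-benzofuran-5-yl]-1-(2,4-dihydroxyphenyl)prop-2-en-1-one | O=C(/C=C/c1ccc2c(c1)[C@H](C(=O)c1ccc(O)cc1O)[C@@H](c1ccc(O)cc1)O2)c1ccc(O)cc1O | target

**Total step count:** 3. **Longest linear sequence:** 3 (1 + 2 → 3 → 5 → 8).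

**The three steps most likely to fail**

The enantioselective ring closure of step 3 is the least certain, because it is a proposed transformation. The likely problems are:
- a background, non-selective closure;
- competing six-ring closure by the ring A 2-hydroxyl (2,3-diarylchromanone) or flavanone formation at the second chalcone;
- erosion of ee through acid ionisation of the C2–O bond or, with any base, retro-oxa-Michael opening;
- incomplete cis-to-trans equilibration at C3.

The product must therefore be kept neutral to weakly acidic throughout; it is purified on reverse phase with 0.1% formic acid, the ee is followed by chiral HPLC and the trans geometry by the H2–H3 coupling constant. The fallback uses only known chemistry and sets out from compound 4. Step 2 is stopped after the Ag2O stage and filtration, without the hydroxide treatment, and racemic 4 is isolated by chromatography. It is then resolved by preparative chiral SFC on an amylose tris(3,5-dimethylphenylcarbamate) phase (CO2/MeOH with 0.1% formic acid). This gives the target, where the fallback comes back to the route at compound 8, together with its mirror image (2E)-3-[(2R,3R)-3-(2,4-dihydroxybenzoyl)-2-(4-hydroxyphenyl)-2,3-dihydro-1-benzofuran-5-yl]-1-(2,4-dihydroxyphenyl)prop-2-en-1-one F1. The absolute configuration of each fraction is assigned by electronic circular dichroism.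

The oxidative coupling of step 2 is the second risk. The 8–5′ mode competes with 8–8′, 8–O–4′ and over-oxidation; the acidic ring A phenols can bind silver; and yields of this class of coupling are typically only 20–35% (unreacted 3 is recovered). The fallback sets out from 1 and 2, comes back at compound 4, and changes the approach from coupling a free triphenol to coupling a monomer with a single oxidisable phenol. Compound 1 is selectively protected at the 4-hydroxyl (MOMCl, K2CO3, acetone) to give 1-[2-hydroxy-4-(methoxymethoxy)phenyl]ethanone F2. Claisen–Schmidt condensation of this with 2 (KOH, EtOH) gives (2E)-1-[2-hydroxy-4-(methoxymethoxy)phenyl]-3-(4-hydroxyphenyl)prop-2-en-1-one F3. Ag2O coupling of this mono-phenol in acetone/toluene, the best-precedented form of the reaction, gives the racemic trans bis-MOM dimer rac-(2E)-3-{(2S*,3S*)-3-[2-hydroxy-4-(methoxymethoxy)benzoyl]-2-(4-hydroxyphenyl)-2,3-dihydro-1-benzofuran-5-yl}-1-[2-hydroxy-4-(methoxymethoxy)phenyl]prop-2-en-1-one F4. HCl in MeOH at rt removes both MOM groups to give 4, which then goes through the hydroxide stage of step 2 to 5.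

The protecting-group-free condensation of step 1 is the third risk, since the phenoxide of the aldehyde is a poor electrophile and the yield can fall well below half. The fallback sets out from 1 and 2 and comes back at compound 3. Compound 1 is again converted into 1-[2-hydroxy-4-(methoxymethoxy)phenyl]ethanone F2, and 2 is protected (MOMCl, DIPEA, CH2Cl2) as 4-(methoxymethoxy)benzaldehyde F5. Condensation of the two (KOH, EtOH/H2O, rt) gives (2E)-1-[2-hydroxy-4-(methoxymethoxy)phenyl]-3-[4-(methoxymethoxy)phenyl]prop-2-en-1-one F6. Brief treatment with HCl in MeOH at 50 °C releases 3.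

**Further compounds**
F1 | step 3 | (2E)-3-[(2R,3R)-3-(2,4-dihydroxybenzoyl)-2-(4-hydroxyphenyl)-2,3-dihydro-1-benzofuran-5-yl]-1-(2,4-dihydroxyphenyl)prop-2-en-1-one | O=C(/C=C/c1ccc2c(c1)[C@@H](C(=O)c1ccc(O)cc1O)[C@H](c1ccc(O)cc1)O2)c1ccc(O)cc1O
F2 | step 2 | 1-[2-hydroxy-4-(methoxymethoxy)phenyl]ethanone | CC(=O)c1ccc(OCOC)cc1O
F3 | step 2 | (2E)-1-[2-hydroxy-4-(methoxymethoxy)phenyl]-3-(4-hydroxyphenyl)prop-2-en-1-one | O=C(/C=C/c1ccc(O)cc1)c1ccc(OCOC)cc1O
F4 | step 2 | rac-(2E)-3-{(2S*,3S*)-3-[2-hydroxy-4-(methoxymethoxy)benzoyl]-2-(4-hydroxyphenyl)-2,3-dihydro-1-benzofuran-5-yl}-1-[2-hydroxy-4-(methoxymethoxy)phenyl]prop-2-en-1-one (racemate, one enantiomer drawn) | O=C(/C=C/c1ccc2c(c1)[C@H](C(=O)c1ccc(OCOC)cc1O)[C@@H](c1ccc(O)cc1)O2)c1ccc(OCOC)cc1O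
F5 | step 1 | 4-(methoxymethoxy)benzaldehyde | O=Cc1ccc(OCOC)cc1
F6 | step 1 | (2E)-1-[2-hydroxy-4-(methoxymethoxy)phenyl]-3-[4-(methoxymethoxy)phenyl]prop-2-en-1-one | O=C(/C=C/c1ccc(OCOC)cc1)c1ccc(OCOC)cc1O
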